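**Plan**
- Target numbering: OH on C1 and C2, Br on C3, C4 and C6, CH3 on C5 (3,4,6-tribromo-5-methylbenzene-1,2-diol, achiral).
- The retrosynthesis first cuts the C3–Br and C4–Br bonds (late electrophilic bromination) and removes the two O-protecting groups. It then cuts C6–C1 and C6–C5, which lifts the brominated carbon C6 out of the benzene ring and leaves a five-membered diene. Last, O-pivaloyl and O-methyl are removed to reach cyclotene.
- Enabling feature: C6(Br) sits between oxygen-bearing C1 and methyl-bearing C5, and C2 next to C1 is also oxygenated. The carbons that become C1 and C5 are therefore the two ends of the enol double bond of 3-methylcyclopentane-1,2-dione, and a CBr unit pushed into that bond lands at C6.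
- Forward: the five-membered ring is bought. O-methylation and O-pivaloylation of the α′ enolate give the cyclopentadiene. Dibromocarbene then expands it to the benzene ring, the only ring made, with C6–Br in place. Ester cleavage, ether cleavage and bromination at C3 and C4 follow.
- Stereochemistry: the target has none. The cis-fused cyclopropane adduct is racemic and its two centres vanish on aromatisation.

Key step: step 3

Assumption: commercial cyclotene is used as its enol tautomer, 2-hydroxy-3-methylcyclopent-2-en-1-one; every compound of the route is achiral or racemic.

**Step 1**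
Reactants: 1 cyclotene (2-hydroxy-3-methylcyclopent-2-en-1-one)
Product: 3 2-methoxy-3-methylcyclopent-2-en-1-one, via potassium cyclotene enolate 2 (not isolated)
Conditions: Me2SO4, K2CO3, acetone, reflux
Reagents that add atoms: dimethyl sulfate, COS(=O)(=O)OC
Why: Williamson-type O-alkylation of the acidic diosphenol with a hard methylating agent in acetone should favour oxygen over carbon and give the methyl enol ether of the 1,2-dione.

**Step 2**
Reactants: 3 2-methoxy-3-methylcyclopent-2-en-1-one; 4 pivaloyl chloride
Product: 6 5-methoxy-4-methylcyclopenta-1,4-dien-1-yl pivalate, via potassium dienolate 5 (not isolated)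
Conditions: KN(SiMe3)2, THF, −78 °C; inverse addition to t-BuCOCl, THF, −78 → −30 °C; cold pentane/aq. NaHCO3 work-up, solution used at once below −20 °C
Reagents that add atoms: pivaloyl chloride (4), CC(C)(C)C(Cl)=O
Why: Kinetic α′-deprotonation of the enone gives the cross-conjugated potassium dienolate, and the hindered acyl chloride should trap it on oxygen (enol ester formation), while inverse addition and low temperature limit proton transfer to the product, 1,5-hydrogen shift and Diels–Alder dimerisation.

**Step 3**
Reactants: 6 5-methoxy-4-methylcyclopenta-1,4-dien-1-yl pivalate; 7 bromoform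
Product: 10 3-bromo-2-methoxy-4-methylphenyl pivalate, via dibromocyclopropane adduct 8 (not isolated), via arenium bromide 9 (not isolated)
Conditions: CHBr3 (1.5 equiv), KOt-Bu (2.6 equiv, solid, added last in portions), pentane, −30 °C, then 0 °C
Reagents that add atoms: bromoform (7), BrC(Br)Br
Why: KOt-Bu deprotonates bromoform and the tribromomethanide loses bromide (α-elimination) to give dibromocarbene, an electrophile that adds in a [2+1] sense to the tetrasubstituted double bond of 6 carrying OCH3 and CH3, giving the cis-fused gem-dibromocyclopropane 8. Disrotatory electrocyclic opening of 8 with departure of the endo bromide, pushed by the methoxy oxygen, breaks the bond that was the enol ether double bond, so the carbene carbon stays bonded to both former alkene carbons (C6–C1 and C6–C5 of the target) and the five-membered ring becomes the six-membered cation 9; the benzene ring is thus closed by a cyclopropyl-to-allyl cation ring expansion. Cation 9 is an arenium ion whose only sp3 carbon is the former ring CH2, and loss of that proton to tert-butoxide should give arene 10 with bromine between the methoxy-bearing and the methyl-bearing carbon, without an oxidant because dione and carbene together already stand at the oxidation level of a bromocatechol. The closest known reaction type is the dihalocarbene ring expansion of cyclopentadiene to halobenzenes and of indenes to 2-halonaphthalenes, the all-carbon analogue of the Ciamician–Dennstedt pyrrole-to-pyridine expansion, together with the dibromocarbene ring expansion of cyclic enol ethers to 2-bromoenones. No stereocentre is set for the target, since the two of racemic 8 are destroyed on aromatisation. The step needs site selectivity between the two double bonds and a diene that neither shifts its double bonds nor loses its ring proton to base: the first is secured by the donor methoxy group on a fully substituted alkene against the acyl-deactivated enol pivalate, the second by working at or below 0 °C and adding the base last to an excess of the more readily deprotonated bromoform.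

**Step 4**
Reactants: 10 3-bromo-2-methoxy-4-methylphenyl pivalate
Product: 12 3-bromo-2-methoxy-4-methylphenol, via sodium aryloxide 11 (not isolated)
Conditions: NaOMe (1.2 equiv), MeOH, 0 °C → rt; AcOH quench
Reagents that add atoms: none
Why: Methoxide transesterification of the aryl ester is driven by the good aryloxide leaving group, and doing it before the ether cleavage keeps base away from an air-sensitive catechol.

**Step 5**
Reactants: 12 3-bromo-2-methoxy-4-methylphenol
Product: 14 3-bromo-4-methylbenzene-1,2-diol, via bromodioxaborole 13 (not isolated)
Conditions: BBr3, CH2Cl2, −78 → 0 °C; H2O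
Reagents that add atoms: none
Why: Lewis acid ether cleavage, in which BBr3 binds the phenol and the neighbouring ether oxygen, bromide removes the methyl group by SN2 to give the cyclic bromoboronate 13, and water releases the catechol while the aryl bromide and the ring methyl stay untouched.

**Step 6**
Reactants: 14 3-bromo-4-methylbenzene-1,2-diol
Product: 16 3,4,6-tribromo-5-methylbenzene-1,2-diol, via dibromocatechol 15 (not isolated)
Conditions: Br2 (2.2 equiv), AcOH, rt, dark
Reagents that add atoms: bromine, BrBr
Why: Electrophilic aromatic bromination of the strongly activated catechol should fill its only two free positions, C5 of 14 (para to a hydroxyl) first and C6 second, while the HBr formed keeps the medium acidic so that the catechol is not oxidised to the o-quinone and the ionic, dark conditions spare the benzylic methyl.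

**Compound list**
1 | cyclotene, 2-hydroxy-3-methylcyclopent-2-en-1-one | CC1=C(O)C(=O)CC1 | starting material
2 | potassium 2-methyl-5-oxocyclopent-1-en-1-olate (not isolated) | CC1=C([O-])C(=O)CC1.[K+] | intermediate
3 | 2-methoxy-3-methylcyclopent-2-en-1-one | CC1=C(OC)C(=O)CC1 | intermediate
4 | pivaloyl chloride | CC(C)(C)C(Cl)=O | starting material
5 | potassium 5-methoxy-4-methylcyclopenta-1,4-dien-1-olate (not isolated) | CC1=C(OC)C([O-])=CC1.[K+] | intermediate
6 | 5-methoxy-4-methylcyclopenta-1,4-dien-1-yl pivalate (2-pivaloyloxy-3-methoxy-4-methylcyclopenta-1,3-diene) | CC1=C(OC)C(OC(=O)C(C)(C)C)=CC1 | intermediate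
7 | bromoform | BrC(Br)Br | starting material
8 | 6,6-dibromo-1-methoxy-5-methylbicyclo[3.1.0]hex-2-en-2-yl pivalate (cis-fused, racemic, one enantiomer written; not isolated) | C[C@@]12CC=C(OC(=O)C(C)(C)C)[C@]1(OC)C2(Br)Br | intermediate
9 | 2-bromo-1-methoxy-3-methyl-6-(pivaloyloxy)cyclohexa-2,5-dien-1-ylium bromide (arenium ion of 10 protonated at the former CH2, written as its oxocarbenium form; not isolated) | CC1=C(Br)C(=[O+]C)C(OC(=O)C(C)(C)C)=CC1.[Br-] | intermediate
10 | 3-bromo-2-methoxy-4-methylphenyl pivalate | COc1c(Br)c(C)ccc1OC(=O)C(C)(C)C | intermediate
11 | sodium 3-bromo-2-methoxy-4-methylphenolate (not isolated) | COc1c(Br)c(C)ccc1[O-].[Na+] | intermediate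
12 | 3-bromo-2-methoxy-4-methylphenol | COc1c(Br)c(C)ccc1O | intermediate
13 | 2,4-dibromo-5-methyl-1,3,2-benzodioxaborole (not isolated) | Cc1ccc2OB(Br)Oc2c1Br | intermediate
14 | 3-bromo-4-methylbenzene-1,2-diol | Cc1ccc(O)c(O)c1Br | intermediate
15 | 3,5-dibromo-4-methylbenzene-1,2-diol (not isolated) | Cc1c(Br)cc(O)c(O)c1Br | intermediate
16 | 3,4,6-tribromo-5-methylbenzene-1,2-diol | Cc1c(Br)c(O)c(O)c(Br)c1Br | target

**Totals**
Total step count: 6. Longest linear sequence: 6 steps (1 → 16).

**Steps most likely to fail**

Step 3. The base may deprotonate the ring CH2 of the diene instead of bromoform, the double bonds may migrate by 1,5-hydrogen shift before cyclopropanation, the carbene may add to the enol ester double bond, or tert-butoxide may cleave the enol ester. The fallback sets out from enone 3 and puts the same C6–C1 and C6–C5 bonds into a monoene, reaching the aromatic oxidation level by a separate dehydrogenation. The ketone would be reduced with i-Bu2AlH (toluene, −78 °C) to racemic 2-methoxy-3-methylcyclopent-2-en-1-ol F1. Acylation with 4 (pyridine, catalytic 4-dimethylaminopyridine, CH2Cl2, 0 °C) would give 2-methoxy-3-methylcyclopent-2-en-1-yl pivalate F2, which has one isolated enol ether double bond and no acidic ring proton. CHBr3/KOt-Bu in pentane should give 6,6-dibromo-1-methoxy-5-methylbicyclo[3.1.0]hexan-2-yl pivalate F3, which is not isolated. It opens on warming, and aqueous NaHCO3 work-up hydrolyses the oxocarbenium ion to 3-bromo-4-methyl-2-oxocyclohex-3-en-1-yl pivalate F4; this is the established ring expansion of cyclic enol ethers to 2-bromoenones. Dehydrogenation with 2,3-dichloro-5,6-dicyano-1,4-benzoquinone and catalytic TsOH in dioxane at reflux should aromatise F4 to 3-bromo-2-hydroxy-4-methylphenyl pivalate F5. Acid methanolysis (HCl, MeOH, reflux) then comes back to the route at catechol 14.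

Step 2. Acylation may go to carbon instead of oxygen, the enolate may be quenched by proton transfer from the acidic diene product, and the diene may isomerise or dimerise on handling. The fallback sets out from enone 3 and traps it by soft enolisation, which is O-selective and needs no free enolate. i-Pr3SiOSO2CF3 and Et3N (CH2Cl2, 0 °C) would give triisopropyl[(5-methoxy-4-methylcyclopenta-1,4-dien-1-yl)oxy]silane F6, which cannot be cleaved by alkoxide. The carbene ring expansion under the conditions of step 3 would pass through {[6,6-dibromo-1-methoxy-5-methylbicyclo[3.1.0]hex-2-en-2-yl]oxy}triisopropylsilane F7 to (3-bromo-2-methoxy-4-methylphenoxy)triisopropylsilane F8. Site selection then rests on the steric shield of the triisopropylsilyl group and the full substitution of the methoxy alkene instead of on acyl deactivation. Bu4NF in THF comes back to the route at phenol 12.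

Step 6. Bromine may oxidise the catechol to the o-quinone, or the second bromination may stall. The fallback sets out from phenol 12 and brominates before the catechol is unveiled. Br2 in AcOH at room temperature should give 2,3,5-tribromo-6-methoxy-4-methylphenol F9, a monoether that cannot pass to an o-quinone. BBr3 in CH2Cl2 then cleaves the ether through 2,4,6,7-tetrabromo-5-methyl-1,3,2-benzodioxaborole F10, and water releases target 16 under non-oxidising conditions.

**Further compounds**
F1 | step 3 | 2-methoxy-3-methylcyclopent-2-en-1-ol (racemic) | CC1=C(OC)C(O)CC1
F2 | step 3 | 2-methoxy-3-methylcyclopent-2-en-1-yl pivalate (racemic) | CC1=C(OC)C(OC(=O)C(C)(C)C)CC1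
F3 | step 3 | 6,6-dibromo-1-methoxy-5-methylbicyclo[3.1.0]hexan-2-yl pivalate (cis-fused, racemic, C2 configuration left open; not isolated) | C[C@@]12CCC(OC(=O)C(C)(C)C)[C@]1(OC)C2(Br)Br
F4 | step 3 | 3-bromo-4-methyl-2-oxocyclohex-3-en-1-yl pivalate (racemic) | CC1=C(Br)C(=O)C(OC(=O)C(C)(C)C)CC1
F5 | step 3 | 3-bromo-2-hydroxy-4-methylphenyl pivalate | Cc1ccc(OC(=O)C(C)(C)C)c(O)c1Br
F6 | step 2 | triisopropyl[(5-methoxy-4-methylcyclopenta-1,4-dien-1-yl)oxy]silane | CC1=C(OC)C(O[Si](C(C)C)(C(C)C)C(C)C)=CC1
F7 | step 2 | {[6,6-dibromo-1-methoxy-5-methylbicyclo[3.1.0]hex-2-en-2-yl]oxy}triisopropylsilane (cis-fused, racemic, one enantiomer written; not isolated) | C[C@@]12CC=C(O[Si](C(C)C)(C(C)C)C(C)C)[C@]1(OC)C2(Br)Br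
F8 | step 2 | (3-bromo-2-methoxy-4-methylphenoxy)triisopropylsilane | COc1c(Br)c(C)ccc1O[Si](C(C)C)(C(C)C)C(C)C
F9 | step 6 | 2,3,5-tribromo-6-methoxy-4-methylphenol | COc1c(O)c(Br)c(Br)c(C)c1Br
F10 | step 6 | 2,4,6,7-tetrabromo-5-methyl-1,3,2-benzodioxaborole (not isolated) | Cc1c(Br)c(Br)c2OB(Br)Oc2c1Br
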